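**Strategy.** Ring B of the bicyclo[3.3.1]nonane core (C1–C2–C3–C4–C5–C9, C9 being the bridging ketone) is the acylphloroglucinol ring. It is cut into a four-atom C9–C1–C2–C3 unit, stored as a 3,3-disubstituted 6-aryl-pyran-2,4-dione, and the two-atom C5–C4 unit of a methyl ester, both carried by the C8–C7–C6 chain. One base-triggered relay of two Claisen condensations closes rings A and B: the C5 ester enolate opens the enol lactone at C9, and the aroyl diketone enolate thus released attacks the C4 ester. The precursor is assembled on a 4-hydroxy-6-aryl-2-pyrone, with C7 set by Evans alkylation and C1 by a chirality-transferring Claisen rearrangement.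

Key step: step 14

Remark: atom labels follow the core numbering (C1 and C5 bridgeheads, C6 the ring CH2, C7 the geranyl-bearing CH, C8 the CMe2 carbon); the target is one of the equilibrating enol tautomers of its triketone, C5 in 20–23 and the new alkene in 19 are inconsequential mixtures, and Ar = 3,4-bis(triisopropylsilyloxy)phenyl.

Step 1
Reactants: 1 methyl 3,4-dihydroxybenzoate
Product: 2 methyl 3,4-bis(triisopropylsilyloxy)benzoate
Conditions: TIPSOTf, 2,6-lutidine, CH2Cl2, 0 °C → rt
Reagents that add atoms: triisopropylsilyl trifluoromethanesulfonate, CC(C)[Si](OS(=O)(=O)C(F)(F)F)(C(C)C)C(C)C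
Why: Silylation of both phenols gives a catechol protection that should survive bases, hydrides, heat and metathesis and that fluoride removes at the end without acid.

Step 2
Reactants: 2 methyl 3,4-bis(triisopropylsilyloxy)benzoate; 3 methyl acetoacetate
Product: 5 6-Ar-4-hydroxy-2H-pyran-2-one, via diketo ester 4 (not isolated)
Conditions: 3, NaH then n-BuLi, THF, 0 °C; 2, 0 °C → rt; aq. HCl; crude 4, DBU (cat.), PhMe, 110 °C
Reagents that add atoms: none
Why: Claisen condensation of the acetoacetate dianion at its terminal carbon with the aryl ester, followed by base-mediated lactonisation of the 3,5-dioxo ester, is the standard route to 6-aryl-4-hydroxy-2-pyrones.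

Step 3
Reactants: 5 6-Ar-4-hydroxy-2H-pyran-2-one; 6 2,2-dimethyl-5-(propan-2-ylidene)-1,3-dioxane-4,6-dione
Product: 7 7-Ar-4,4-dimethyl-3,4-dihydro-2H,5H-pyrano[4,3-b]pyran-2,5-dione (enol lactone: pyrone C3–CMe2–CH2–C(=O)–O–pyrone C4)
Conditions: Yb(OTf)3 (10 mol%), MeNO2, 100 °C
Reagents that add atoms: none
Why: Lewis-acid-catalysed Michael addition of the nucleophilic pyrone C3 to the alkylidene Meldrum's acid, then O-acylation with loss of acetone and CO2, is the domino conjugate addition/lactonisation known for phenols and 4-hydroxycoumarins; it forms the C1–C8 bond and the quaternary C8.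

Step 4
Reactants: 7 the pyranopyrandione; 8 (S)-4-benzyloxazolidin-2-one
Product: 9 (S)-4-benzyl-3-[3-(6-Ar-4-hydroxy-2-oxo-2H-pyran-3-yl)-3-methylbutanoyl]oxazolidin-2-one
Conditions: 8, n-BuLi, THF, −78 °C; then 7, −78 → 0 °C; aq. NH4Cl
Reagents that add atoms: none
Why: N-Acylation of the lithiated oxazolidinone by the activated enol ester should be clean, because the pyronate is by far the better leaving group and the conjugated pyrone carbonyl is much less electrophilic.

Step 5
Reactants: 9 the hydroxypyrone imide; 10 (R)-but-3-en-2-ol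
Product: 11 the 4-[(S)-but-3-en-2-yloxy] ether of 9
Conditions: PPh3, DIAD, THF, 0 °C → rt
Reagents that add atoms: none
Why: Mitsunobu etherification of the acidic pyrone 4-OH proceeds with inversion at the carbinol carbon and gives the (S)-configured allyl ether, which protects the pyrone and later carries the stereochemical information to C1.

Step 6
Reactants: 11 the ether imide; 12 geranyl bromide
Product: 13 (S)-4-benzyl-3-[(2S,4E)-2-{2-[6-Ar-4-((S)-but-3-en-2-yloxy)-2-oxo-2H-pyran-3-yl]propan-2-yl}-5,9-dimethyldeca-4,8-dienoyl]oxazolidin-2-one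
Conditions: NaHMDS, THF, −78 °C; then 12, −78 → −40 °C
Reagents that add atoms: none
Why: Evans alkylation: the chelated Z-sodium enolate is attacked by the allylic bromide on the face away from the benzyl group, which sets C7 as (S) in the imide, the configuration of the target.

Step 7
Reactants: 13 the alkylated imide
Product: 14 6-Ar-4-[(S)-but-3-en-2-yloxy]-3-[(3S,5E)-3-(hydroxymethyl)-2,6,10-trimethylundeca-5,9-dien-2-yl]-2H-pyran-2-one
Conditions: LiBH4, MeOH (1 equiv), THF, 0 °C
Reagents that add atoms: none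
Why: Reductive removal of the auxiliary at the exocyclic imide carbonyl should spare the deactivated 4-alkoxypyrone carbonyl at 0 °C and does not touch C7.

Step 8
Reactants: 14 the primary alcohol
Product: 15 (2S,4E)-2-{2-[6-Ar-4-((S)-but-3-en-2-yloxy)-2-oxo-2H-pyran-3-yl]propan-2-yl}-5,9-dimethyldeca-4,8-dienal
Conditions: Dess–Martin periodinane, NaHCO3, CH2Cl2, 0 °C → rt
Reagents that add atoms: none
Why: Buffered Dess–Martin oxidation gives the aldehyde without acid or base strong enough to epimerise the hindered C7 centre, and avoids an electrophilic C6 that the pyrone oxygens could capture.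

Step 9
Reactants: 16 trimethyl phosphonoacetate; 17 1-bromo-3-methylbut-2-ene
Product: 18 methyl 2-(dimethoxyphosphoryl)-5-methylhex-4-enoate
Conditions: NaH, THF, 0 °C; then 17, rt
Reagents that add atoms: none
Why: C-Alkylation of the phosphonoacetate anion with the reactive allylic bromide is a standard way to α-substituted Horner–Wadsworth–Emmons reagents.

Step 10
Reactants: 15 the aldehyde; 18 the phosphonate
Product: 19 methyl (6E)-4-{2-[6-Ar-4-((S)-but-3-en-2-yloxy)-2-oxo-2H-pyran-3-yl]propan-2-yl}-7,11-dimethyl-2-(3-methylbut-2-en-1-yl)dodeca-2,6,10-trienoate (C4 = C7 unchanged, 2E/2Z mixture)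
Conditions: 18, NaH, THF, 0 °C; then 15, 0 → 40 °C
Reagents that add atoms: none
Why: Horner–Wadsworth–Emmons olefination builds the C6–C5 bond with prenyl and ester already on C5; the alkene geometry is irrelevant because it is reduced next.

Step 11
Reactants: 19 the enoate
Product: 20 methyl (6E)-4-{2-[6-Ar-4-((S)-but-3-en-2-yloxy)-2-oxo-2H-pyran-3-yl]propan-2-yl}-7,11-dimethyl-2-(3-methylbut-2-en-1-yl)dodeca-6,10-dienoate (C7 unchanged, both C5 epimers)
Conditions: Cu(OAc)2·H2O (5 mol%), 1,2-bis(diphenylphosphino)benzene (5 mol%), (Me2HSi)2O, t-BuOH, PhMe, rt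
Reagents that add atoms: none
Why: Copper hydride conjugate reduction is selective for the enoate over isolated alkenes and the tetrasubstituted alkoxypyrone; C5 forms as both epimers, which does not matter because it is enolised in step 14.

Step 12
Reactants: 20 the allyl pyronyl ether
Product: 21 methyl (6E)-4-{2-[(3R)-6-Ar-3-((E)-but-2-en-1-yl)-2,4-dioxo-3,4-dihydro-2H-pyran-3-yl]propan-2-yl}-7,11-dimethyl-2-(3-methylbut-2-en-1-yl)dodeca-6,10-dienoate
Conditions: PhMe, 110 °C (sealed tube)
Reagents that add atoms: none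
Why: Claisen rearrangement from O4 to C3 of the pyrone through a chair transition state with the methyl group equatorial should deliver the allyl terminus to the face dictated by the (S)-ether carbon, which sets the quaternary C1 (3R in the pyrandione) next to C8 and gives the E-butenyl chain.

Step 13
Reactants: 21 the butenyl pyrandione; 22 2-methylbut-2-ene
Product: 23 methyl (6E)-4-{2-[(3R)-6-Ar-3-(3-methylbut-2-en-1-yl)-2,4-dioxo-3,4-dihydro-2H-pyran-3-yl]propan-2-yl}-7,11-dimethyl-2-(3-methylbut-2-en-1-yl)dodeca-6,10-dienoate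
Conditions: second-generation Grubbs catalyst (5 mol%), 22 (excess), CH2Cl2, 35 °C
Reagents that add atoms: none
Why: Olefin cross-metathesis exchanges the ethylidene end of the disubstituted butenyl alkene for isopropylidene much faster than it attacks the trisubstituted prenyl and geranyl alkenes, giving the C1 prenyl group.

Step 14
Reactants: 23 the prenyl pyrandione ester
Product: 25 oblongifolin B 3',4'-bis(triisopropylsilyl) ether, via cyclohexanone keto ester 24 (not isolated)
Conditions: LiHMDS (2.5 equiv), THF, −78 → 50 °C; then aq. HCl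
Reagents that add atoms: none
Why: LiHMDS removes the only acidic proton (C5–H of the ester), the lithium enolate adds through C5 to the C9 lactone carbonyl of the pyrandione, and collapse of the tetrahedral intermediate opens the enol lactone to cyclohexanone 24, whose released aroylacetyl enolate then attacks the C4 ester through C3 on warming, expels methoxide and ends as the stable triketone enolate. The closest known reaction type is the domino Dieckmann (Claisen) condensation, with the enol lactone as acyl donor in the way diketene and enol lactones acylate enolates. Ring A closes 6-exo-trig at C9 by addition–elimination and ring B closes 6-exo-trig at C4. The new quaternary centre C5 is fixed by the bicycle itself: only the epimer of 24 with the ester cis to the C1 side chain can bridge, and the trans epimer should be returned by methoxide through retro-Dieckmann cleavage of the C9–C5 bond, while C1 and C7 are not touched. The step needs attack at C9 and not at the C2 ketone, which is secured because addition to the vinylogous ester carbonyl C2 is a reversible aldol whereas substitution at C9 releases a stabilised enolate irreversibly, and it needs a substrate without other acidic protons, which the fully substituted C1 provides.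

Step 15
Reactants: 25 the bis-silyl ether
Product: 26 oblongifolin B
Conditions: TBAF, AcOH, THF, 0 °C
Reagents that add atoms: none
Why: Buffered fluoride cleaves both aryl silyl ethers without acid, so the prenyl groups cannot cyclise onto the enol and no stereocentre is affected.

**Compound list**

1 | methyl 3,4-dihydroxybenzoate | COC(=O)c1ccc(O)c(O)c1 | starting material
2 | methyl 3,4-bis(triisopropylsilyloxy)benzoate | COC(=O)c1ccc(O[Si](C(C)C)(C(C)C)C(C)C)c(O[Si](C(C)C)(C(C)C)C(C)C)c1 | intermediate
3 | methyl acetoacetate | COC(=O)CC(C)=O | starting material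
4 | methyl 5-Ar-3,5-dioxopentanoate | COC(=O)CC(=O)CC(=O)c1ccc(O[Si](C(C)C)(C(C)C)C(C)C)c(O[Si](C(C)C)(C(C)C)C(C)C)c1 | intermediate
5 | 6-Ar-4-hydroxy-2H-pyran-2-one | O=C1C=C(O)C=C(c2ccc(O[Si](C(C)C)(C(C)C)C(C)C)c(O[Si](C(C)C)(C(C)C)C(C)C)c2)O1 | intermediate
6 | 2,2-dimethyl-5-(propan-2-ylidene)-1,3-dioxane-4,6-dione | CC(C)=C1C(=O)OC(C)(C)OC1=O | starting material
7 | 7-Ar-4,4-dimethyl-3,4-dihydro-2H,5H-pyrano[4,3-b]pyran-2,5-dione | O=C1CC(C)(C)C2=C(O1)C=C(c3ccc(O[Si](C(C)C)(C(C)C)C(C)C)c(O[Si](C(C)C)(C(C)C)C(C)C)c3)OC2=O | intermediate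
8 | (S)-4-benzyloxazolidin-2-one | O=C1OC[C@H](Cc2ccccc2)N1 | starting material
9 | (S)-4-benzyl-3-[3-(6-Ar-4-hydroxy-2-oxo-2H-pyran-3-yl)-3-methylbutanoyl]oxazolidin-2-one | O=C1OC[C@H](Cc2ccccc2)N1C(=O)CC(C)(C)C3=C(O)C=C(c4ccc(O[Si](C(C)C)(C(C)C)C(C)C)c(O[Si](C(C)C)(C(C)C)C(C)C)c4)OC3=O | intermediate
10 | (R)-but-3-en-2-ol | C[C@@H](O)C=C | starting material
11 | 4-[(S)-but-3-en-2-yloxy] ether of 9 | O=C1OC[C@H](Cc2ccccc2)N1C(=O)CC(C)(C)C3=C(O[C@@H](C)C=C)C=C(c4ccc(O[Si](C(C)C)(C(C)C)C(C)C)c(O[Si](C(C)C)(C(C)C)C(C)C)c4)OC3=O | intermediate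
12 | geranyl bromide | CC(C)=CCC/C(C)=C/CBr | starting material
13 | (2S)-geranylated imide | CC(C)=CCC/C(C)=C/C[C@H](C(=O)N1[C@@H](Cc2ccccc2)COC1=O)C(C)(C)C3=C(O[C@@H](C)C=C)C=C(c4ccc(O[Si](C(C)C)(C(C)C)C(C)C)c(O[Si](C(C)C)(C(C)C)C(C)C)c4)OC3=O | intermediate
14 | primary alcohol (C6–OH) | CC(C)=CCC/C(C)=C/C[C@H](CO)C(C)(C)C1=C(O[C@@H](C)C=C)C=C(c2ccc(O[Si](C(C)C)(C(C)C)C(C)C)c(O[Si](C(C)C)(C(C)C)C(C)C)c2)OC1=O | intermediate
15 | aldehyde (C6) | CC(C)=CCC/C(C)=C/C[C@H](C=O)C(C)(C)C1=C(O[C@@H](C)C=C)C=C(c2ccc(O[Si](C(C)C)(C(C)C)C(C)C)c(O[Si](C(C)C)(C(C)C)C(C)C)c2)OC1=O | intermediate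
16 | trimethyl phosphonoacetate | COC(=O)CP(=O)(OC)OC | starting material
17 | 1-bromo-3-methylbut-2-ene | CC(C)=CCBr | starting material
18 | methyl 2-(dimethoxyphosphoryl)-5-methylhex-4-enoate | COC(=O)C(CC=C(C)C)P(=O)(OC)OC | intermediate
19 | enoate (C6=C5, E/Z mixture) | CC(C)=CCC/C(C)=C/C[C@H](C=C(CC=C(C)C)C(=O)OC)C(C)(C)C1=C(O[C@@H](C)C=C)C=C(c2ccc(O[Si](C(C)C)(C(C)C)C(C)C)c(O[Si](C(C)C)(C(C)C)C(C)C)c2)OC1=O | intermediate
20 | saturated ester with allyl pyronyl ether (C5 epimers) | CC(C)=CCC/C(C)=C/C[C@H](CC(CC=C(C)C)C(=O)OC)C(C)(C)C1=C(O[C@@H](C)C=C)C=C(c2ccc(O[Si](C(C)C)(C(C)C)C(C)C)c(O[Si](C(C)C)(C(C)C)C(C)C)c2)OC1=O | intermediate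
21 | (3R)-3-[(E)-but-2-enyl]pyran-2,4-dione ester | CC(C)=CCC/C(C)=C/C[C@H](CC(CC=C(C)C)C(=O)OC)C(C)(C)[C@]1(C/C=C/C)C(=O)C=C(c2ccc(O[Si](C(C)C)(C(C)C)C(C)C)c(O[Si](C(C)C)(C(C)C)C(C)C)c2)OC1=O | intermediate
22 | 2-methylbut-2-ene | CC=C(C)C | starting material
23 | (3R)-3-prenylpyran-2,4-dione ester (key-step precursor) | CC(C)=CCC/C(C)=C/C[C@H](CC(CC=C(C)C)C(=O)OC)C(C)(C)[C@]1(CC=C(C)C)C(=O)C=C(c2ccc(O[Si](C(C)C)(C(C)C)C(C)C)c(O[Si](C(C)C)(C(C)C)C(C)C)c2)OC1=O | intermediate
24 | methyl 3-(3-Ar-3-oxopropanoyl)-5-geranyl-4,4-dimethyl-2-oxo-1,3-bis(3-methylbut-2-enyl)cyclohexane-1-carboxylate, configured as in the target | CC(C)=CCC/C(C)=C/C[C@@H]1C[C@](C(=O)OC)(CC=C(C)C)C(=O)[C@@](CC=C(C)C)(C(=O)CC(=O)c2ccc(O[Si](C(C)C)(C(C)C)C(C)C)c(O[Si](C(C)C)(C(C)C)C(C)C)c2)C1(C)C | intermediate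
25 | oblongifolin B 3',4'-bis(triisopropylsilyl) ether | CC(C)=CCC/C(C)=C/C[C@@H]1C[C@]2(CC=C(C)C)C(=O)[C@@](CC=C(C)C)(C(=O)C(C(=O)c3ccc(O[Si](C(C)C)(C(C)C)C(C)C)c(O[Si](C(C)C)(C(C)C)C(C)C)c3)=C2O)C1(C)C | intermediate
26 | oblongifolin B | CC(C)=CCC/C(C)=C/C[C@@H]1C[C@]2(CC=C(C)C)C(=O)[C@@](CC=C(C)C)(C(=O)C(C(=O)c3ccc(O)c(O)c3)=C2O)C1(C)C | target

**Step count.** 15 steps in total; the longest linear sequence is 14 steps (steps 1–8 and 10–15), step 9 being a one-step branch.

**Steps most likely to fail**

Step 14 (key step). The C5 enolate may attack from the face that leaves ester and aroylacetyl chain trans, so that ring B cannot close and correction depends on a slow retro-Dieckmann; methoxide may also cleave the aroylacetyl group by retro-Claisen. The fallback sets out from 23. Methanolysis of the enol lactone (NaOMe cat., MeOH, 0 °C) should give the open-chain compound dimethyl 2-(3-Ar-3-oxopropanoyl)-4-geranyl-3,3-dimethyl-2,6-bis(3-methylbut-2-enyl)heptanedioate F1. F1 is then cyclised as a classical double Dieckmann condensation under fully equilibrating conditions (KOt-Bu, THF/t-BuOH, 0 → 50 °C). There all keto ester isomers interconvert and only the cis isomer is drained to the triketone enolate. The fallback returns to the route at 25.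

Step 12. Chirality transfer may erode through competing chair and boat transition states, or the secondary allyl group may be lost thermally by ionisation or elimination. If the boat path dominated cleanly, the enantiomeric alcohol in step 5 would correct the outcome. The fallback proper sets out from 20 and replaces the pericyclic step by an ionic one: zerovalent palladium with a chiral ligand (Pd2(dba)3·CHCl3, DACH-phenyl Trost ligand, PhMe, rt) ionises the pyronyl allyl ether. The π-butenyl complex is recaptured at pyrone C3 through its unsubstituted terminus, so the face is chosen by the ligand (its enantiomer fixed in a test run). No new compound is made (F0) and the route is rejoined at 21.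

Step 13. Metathesis may cut the geranyl chain at its internal trisubstituted alkene, or stall at the hindered butenyl group. The fallback sets out from 20 and avoids metathesis. The butenyl ether is removed with Pd(PPh3)4 and pyrrolidine to give the free 4-hydroxypyrone ester F2. F2 is then prenylated at C3 by palladium-catalysed asymmetric allylic alkylation (methyl 3-methylbut-2-enyl carbonate, Pd2(dba)3·CHCl3, DACH-phenyl Trost ligand), the hindered nucleophile attacking the unsubstituted terminus. This gives 23 directly, where the route is rejoined.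

**Further compounds**

F1 | step 14 | dimethyl 2-(3-Ar-3-oxopropanoyl)-4-geranyl-3,3-dimethyl-2,6-bis(3-methylbut-2-enyl)heptanedioate (C1 and C7 as in 23) | CC(C)=CCC/C(C)=C/C[C@H](CC(CC=C(C)C)C(=O)OC)C(C)(C)[C@](C(=O)OC)(CC=C(C)C)C(=O)CC(=O)c1ccc(O[Si](C(C)C)(C(C)C)C(C)C)c(O[Si](C(C)C)(C(C)C)C(C)C)c1
F2 | step 13 | 4-hydroxypyrone ester (20 without the butenyl group) | CC(C)=CCC/C(C)=C/C[C@H](CC(CC=C(C)C)C(=O)OC)C(C)(C)C1=C(O)C=C(c2ccc(O[Si](C(C)C)(C(C)C)C(C)C)c(O[Si](C(C)C)(C(C)C)C(C)C)c2)OC1=O
F0 | step 12 | none | none
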